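Partner, a single-handed reagent, meets a racemate and disappears as it works. In the ash run at 3.00 h, left-handed product stands at 12.9% against 4.6% of right-handed product.

| flask | left-handed substrate | right-handed substrate | partner | remark | time |
|---|---|---|---|---|---|
| cedar | 45 mM | 45 mM | 130 mM | run made earlier |  |
| ash | 45 mM | 45 mM | 180 mM | run made earlier |  |
| Friday's | 45 mM | 45 mM | 90.0 mM |  | 6.0 h |
| Tuesday's | 45 mM | 45 mM | 150 mM |  | 2.0 h |

| run | time / h | left-handed product / % | right-handed product / % |
|---|---|---|---|
| cedar | 0.417 | 3.5 | 1.0 |
| cedar | 0.833 | 5.7 | 1.3 |
| cedar | 1.33 | 7.6 | 2.9 |
| cedar | 1.50 | 7.8 | 3.0 |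
| cedar | 2.00 | 8.7 | 2.7 |
| cedar | 2.50 | 9.6 | 2.9 |
| cedar | 3.00 | 9.4 | 2.9 |
| ash | 0.250 | 3.4 | 1.4 |
| ash | 0.333 | 3.8 | 2.0 |
| ash | 0.500 | 5.1 | 1.8 |
| ash | 0.833 | 7.9 | 2.8 |
| ash | 1.33 | 9.8 | 3.4 |
| ash | 2.00 | 11.7 | 4.3 |
| ash | 3.00 | 12.9 | 4.6 |

(standard deviation of a reading: 0.3 percentage points)

- which of the two ends with the higher excess of left-handed product over right-handed product ("neither" if they lie within 2 percentage points) (Friday's / Tuesday's / neither)
- excess of left-handed product over right-handed product at the end, Friday's
- excess of left-handed product over right-handed product at the end, Tuesday's

- partner is single-handed; left-handed substrate and right-handed substrate are mirror images of each other, charged as a racemate, each of them at the stated concentration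
- steps that have been proposed: partner + left-handed substrate -> left-handed product; partner + right-handed substrate -> right-handed product; left-handed substrate <-> right-handed substrate; partner -> decomposed reagent; partner <-> dormant form
- an excess is the difference of the two amounts in percent of their sum
- an excess is below zero if the other one leads
- the handed part of partner does not stay in what it makes, so the products of the two hands are mirror images too

Turned round, the question is how far apart two conversions must lie for the excesses to differ by the margin. The logarithms of what remains of each hand, summed over the last readings of both runs, give a reading of the selectivity factor: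

s = 3.24

The opening excess then reads E = (s − 1)/(s + 1):

E = 52.9%

With racemisation left out of this reckoning, the excess falls as the left-handed substrate thins. At small conversion, the excess lost per point of conversion, the sag, is E times one minus E squared, halved:

sag = 0.190

A difference of 2 percentage points therefore needs a conversion gap of:

gap = 10.5%

Products per partner charged read 8.75% in the ash run at 3.00 h and 8.00% at 2.00 h. Scaling these by partner, with the last ash reading standing in for Friday's longer time, gives about 8.75% conversion for Friday's and 13.3% for Tuesday's. That difference is smaller than the gap, so this reckoning says neither, with Friday's 0.87 points higher.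

The forecast gave 51% for Friday's, 49% for Tuesday's and neither, holding that “Partner decay therefore sets the conversion”.

The simulation gives 49.6% for Friday's and 48.8% for Tuesday's: neither.

    partner + left-handed substrate → left-handed product (k = 4.30 × 10⁻⁴ /M/s)
    partner + right-handed substrate → right-handed product (k = 1.40 × 10⁻⁴ /M/s)
    left-handed substrate ⇌ right-handed substrate (k = 6.70 × 10⁻⁵ /s)
    partner → decomposed reagent (k = 2.00 × 10⁻⁴ /s)
    partner ⇌ dormant form (K = 0.930, k = 2.70 × 10⁻⁵ /s)

In Friday's, partner's half-life by the step to decomposed reagent alone is 0.96 h, against 10 h by the step to left-handed product alone; at the start the step to decomposed reagent uses ten times as much partner as the step to left-handed product. Partner, the limiting reagent there, is down to 1.3% of its charge at 6.00 h, with 6.07 mM in the dormant form and conversion at 9.91%. With 22 mM of partner, otherwise as Friday's, the products-per-partner reading gives 2.14% conversion, so the sag puts the excess 1.5 points above Friday's. The computed flask gives 50.6%, which is 1.00 point above.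

The numbers in the tables are simulated from invented constants.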